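**Plan**
- Retrosynthetic cuts, in order: (a) the two N–Boc and four O–benzyl bonds; (b) the C2–C3 bond of the butane-1,4-diyl chain between the two secondary amine nitrogens, traced back to a C=C bond and then to two N-allyl termini; (c) in each half, the amide C–N bond and the N–CH2 bond of the propane-1,3-diyl spacer.
- Forward: 1 + 2 → 3 → 4 (amine arm); 5 → 7 (protected acid); 4 + 7 → 9; two molecules of 9 → 10, joining the chain at its centre; 10 → 11 → 13.
- Enabling feature: the molecule is twofold symmetric about the midpoint of the C2–C3 bond of the N–CH2CH2CH2CH2–N chain, so both halves are the same N-allyl carbamate. The two benzene (catechol) rings are spectators and no ring is formed at any stage.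
- Stereochemistry: the target has no stereocentre. The only stereo-element on the way, the E/Z geometry of the alkene in 10, is erased in step 6.

Key step: step 5

Assumption 1: the metathesis should give 10 as an E/Z mixture with E predominating; it is drawn as the E isomer and the mixture is carried on, since both isomers converge on hydrogenation.
Assumption 2: the target is drawn as the neutral free base. The last step passes through the bis(hydrochloride) 12, which is the same compound in protonated form and the sensible storage form for this air-sensitive catechol.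

**Step 1**
Reactants: 1 tert-butyl allylcarbamate; 2 N-(3-bromopropyl)phthalimide
Product: 3 tert-butyl allyl[3-(1,3-dioxoisoindolin-2-yl)propyl]carbamate
Conditions: NaH, DMF, 0 °C; then 2, 0 °C to rt
Reagents that add atoms: none
Why: SN2 N-alkylation of the sodium carbamate formed from the Boc N–H, a standard route to N-Boc N,N-dialkylamines; the hindered carbamate anion should attack the primary C–Br carbon in preference to the imide carbonyl.

**Step 2**
Reactants: 3 tert-butyl allyl[3-(1,3-dioxoisoindolin-2-yl)propyl]carbamate
Product: 4 tert-butyl allyl(3-aminopropyl)carbamate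
Conditions: N2H4·H2O, EtOH (degassed), reflux, argon
Reagents that add atoms: none
Why: Ing–Manske hydrazinolysis (Gabriel amine synthesis) expels phthalhydrazide and frees the primary amine, leaving the Boc carbamate untouched and, with air excluded so that no diimide forms, the terminal alkene as well.

**Step 3**
Reactants: 5 dihydrocaffeic acid
Product: 7 3-[3,4-bis(benzyloxy)phenyl]propanoic acid, via benzyl ester 6 (not isolated)
Conditions: BnBr (3.5 equiv), K2CO3, DMF, 60 °C, argon; then NaOH (aq), MeOH, 60 °C; HCl (aq) to pH 2
Reagents that add atoms: benzyl bromide, BrCc1ccccc1; sodium hydroxide, [Na+].[OH-]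
Why: Williamson O-benzylation of both phenols and the carboxylate, followed by in-flask saponification of the benzyl ester, should return the free acid with the catechol masked as benzyl ethers that survive every step up to the hydrogenolysis in step 6.

**Step 4**
Reactants: 7 3-[3,4-bis(benzyloxy)phenyl]propanoic acid; 4 tert-butyl allyl(3-aminopropyl)carbamate
Product: 9 tert-butyl allyl{3-[3-(3,4-bis(benzyloxy)phenyl)propanamido]propyl}carbamate, via acyl imidazolide 8 (not isolated)
Conditions: CDI (1.05 equiv), THF, rt until CO2 evolution ends; then 4, THF, rt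
Reagents that add atoms: none
Why: Amide coupling through the acyl imidazolide; CDI activates the acid with loss of CO2, and the unhindered primary amine of 4 should then be acylated cleanly because the carbamate nitrogen is not nucleophilic.

**Step 5**
Reactants: 9 tert-butyl allyl{3-[3-(3,4-bis(benzyloxy)phenyl)propanamido]propyl}carbamate (two molecules)
Product: 10 di-tert-butyl (E)-but-2-ene-1,4-diylbis({3-[3-(3,4-bis(benzyloxy)phenyl)propanamido]propyl}carbamate)
Conditions: second-generation Grubbs catalyst RuCl2(H2IMes)(PCy3)(=CHPh) (5 mol%), 1,4-benzoquinone (10 mol%), CH2Cl2 (0.3 M), 40 °C, argon sparge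
Reagents that add atoms: none
Why: Olefin self-metathesis (homodimerising cross-metathesis): the ruthenium benzylidene exchanges with the terminal alkene of 9 to give a ruthenium alkylidene, which adds a second molecule of 9 by [2+2] cycloaddition to a ruthenacyclobutane; cycloreversion releases the internal alkene of 10 and a ruthenium methylidene that re-enters the cycle with loss of ethene. The closest known reaction type is the ruthenium-carbene self-metathesis of N-Boc allylamines to 1,4-bis(carbamoyl)but-2-enes. No ring is closed and no stereocentre is created; the new C=C bond should form mainly as the E isomer under thermodynamic control through secondary metathesis, and its geometry does not matter because step 6 saturates it. The only selectivity needed is clean reaction at the terminal alkene, which the substrate secures by having a single alkene type, a non-basic carbamate on the allylic nitrogen that cannot bind ruthenium, and only inert spectators (secondary amide, aryl benzyl ethers). Sparging away ethene drives the equilibrium, and 1,4-benzoquinone intercepts ruthenium hydrides that would otherwise isomerise the allyl carbamate to an enecarbamate.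

**Step 6**
Reactants: 10 di-tert-butyl (E)-but-2-ene-1,4-diylbis({3-[3-(3,4-bis(benzyloxy)phenyl)propanamido]propyl}carbamate)
Product: 11 di-tert-butyl butane-1,4-diylbis({3-[3-(3,4-dihydroxyphenyl)propanamido]propyl}carbamate)
Conditions: H2 (1 atm), Pd/C (10 wt% Pd), MeOH/THF, rt; filtration under argon
Reagents that add atoms: none
Why: Heterogeneous catalytic hydrogenation over Pd/C should saturate the disubstituted alkene and hydrogenolyse the four aryl benzyl ethers in one operation, while Boc carbamates and amides are inert to these conditions.

**Step 7**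
Reactants: 11 di-tert-butyl butane-1,4-diylbis({3-[3-(3,4-dihydroxyphenyl)propanamido]propyl}carbamate)
Product: 13 kukoamine A, via kukoamine A bis(hydrochloride) 12 (not isolated)
Conditions: HCl (4 M in 1,4-dioxane), 0 °C to rt; evaporate; then NaOMe (2.0 equiv), MeOH, 0 °C, argon; Sephadex LH-20 (MeOH)
Reagents that add atoms: none
Why: Acidolytic Boc cleavage (loss of 2-methylpropene, then decarboxylation of the carbamic acid) gives the bis(hydrochloride), and exactly two equivalents of NaOMe under argon should remove the two HCl without leaving excess base that would promote catechol oxidation.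

**Compound list**
1 | tert-butyl allylcarbamate | C=CCNC(=O)OC(C)(C)C | starting material
2 | N-(3-bromopropyl)phthalimide | O=C1c2ccccc2C(=O)N1CCCBr | starting material
3 | tert-butyl allyl[3-(1,3-dioxoisoindolin-2-yl)propyl]carbamate | C=CCN(CCCN1C(=O)c2ccccc2C1=O)C(=O)OC(C)(C)C | intermediate
4 | tert-butyl allyl(3-aminopropyl)carbamate | C=CCN(CCCN)C(=O)OC(C)(C)C | intermediate
5 | dihydrocaffeic acid, 3-(3,4-dihydroxyphenyl)propanoic acid | OC(=O)CCc1ccc(O)c(O)c1 | starting material
6 | benzyl 3-[3,4-bis(benzyloxy)phenyl]propanoate | O=C(CCc1ccc(OCc2ccccc2)c(OCc2ccccc2)c1)OCc1ccccc1 | intermediate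
7 | 3-[3,4-bis(benzyloxy)phenyl]propanoic acid | OC(=O)CCc1ccc(OCc2ccccc2)c(OCc2ccccc2)c1 | intermediate
8 | 3-[3,4-bis(benzyloxy)phenyl]-1-(imidazol-1-yl)propan-1-one (acyl imidazolide) | O=C(CCc1ccc(OCc2ccccc2)c(OCc2ccccc2)c1)n1ccnc1 | intermediate
9 | tert-butyl allyl{3-[3-(3,4-bis(benzyloxy)phenyl)propanamido]propyl}carbamate | C=CCN(CCCNC(=O)CCc1ccc(OCc2ccccc2)c(OCc2ccccc2)c1)C(=O)OC(C)(C)C | intermediate
10 | di-tert-butyl (E)-but-2-ene-1,4-diylbis({3-[3-(3,4-bis(benzyloxy)phenyl)propanamido]propyl}carbamate) | O=C(CCc1ccc(OCc2ccccc2)c(OCc2ccccc2)c1)NCCCN(C(=O)OC(C)(C)C)C/C=C/CN(C(=O)OC(C)(C)C)CCCNC(=O)CCc1ccc(OCc2ccccc2)c(OCc2ccccc2)c1 | intermediate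
11 | di-tert-butyl butane-1,4-diylbis({3-[3-(3,4-dihydroxyphenyl)propanamido]propyl}carbamate) | O=C(CCc1ccc(O)c(O)c1)NCCCN(C(=O)OC(C)(C)C)CCCCN(C(=O)OC(C)(C)C)CCCNC(=O)CCc1ccc(O)c(O)c1 | intermediate
12 | kukoamine A bis(hydrochloride) | O=C(CCc1ccc(O)c(O)c1)NCCC[NH2+]CCCC[NH2+]CCCNC(=O)CCc1ccc(O)c(O)c1.[Cl-].[Cl-] | intermediate
13 | kukoamine A, N,N'-[butane-1,4-diylbis(azanediylpropane-3,1-diyl)]bis[3-(3,4-dihydroxyphenyl)propanamide] | O=C(CCc1ccc(O)c(O)c1)NCCCNCCCCNCCCNC(=O)CCc1ccc(O)c(O)c1 | target

**Count**
Total steps: 7. Longest linear sequence: 6 (steps 1, 2, 4, 5, 6, 7); step 3 is the convergent branch.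

**Steps most likely to fail**

Step 5. The homodimerisation may stall at partial conversion because the hydrogen-bonding amide substrate aggregates and slows turnover, so that ruthenium hydrides from catalyst decay migrate the double bond into an unreactive enecarbamate. The fallback moves the same C=C formation ahead of the acylation. Setting out from 3, which has no N–H donor and no benzyl ethers, self-metathesis with second-generation Grubbs catalyst RuCl2(H2IMes)(PCy3)(=CHPh) in CH2Cl2 at 40 °C should give di-tert-butyl (E)-but-2-ene-1,4-diylbis{[3-(1,3-dioxoisoindolin-2-yl)propyl]carbamate} F1. Hydrazinolysis (N2H4·H2O, EtOH, reflux, argon) should free di-tert-butyl (E)-but-2-ene-1,4-diylbis[(3-aminopropyl)carbamate] F2. Twofold acylation of F2 with two equivalents of acyl imidazolide 8 (from 7 and CDI as in step 4) returns to the route at 10.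

Step 1. Base-induced elimination of HBr from the bromide and attack of the carbamate anion on the imide carbonyl may compete with N-alkylation. The fallback avoids an imide in the presence of strong base. Setting out from 1, alkylation (NaH, DMF, 0 °C to rt) with 3-azidopropyl 4-methylbenzenesulfonate (commercial, or made from 3-azidopropan-1-ol and TsCl) should give tert-butyl allyl(3-azidopropyl)carbamate F3. Staudinger reduction (PPh3, THF/H2O, rt to 50 °C), which leaves the alkene alone, returns to the route at 4.

Step 7. Once the ammonium salt is neutralised, the electron-rich catechol may be oxidised to the o-quinone and attacked by the freed amines, and the very polar free base may be lost on desalting. The fallback reverses the order of the two deprotections so that the catechol is never exposed to base. Setting out from 10, Boc cleavage with CF3CO2H in CH2Cl2 at 0 °C to rt, followed by an aqueous NaOH wash (harmless while the phenols are still benzylated), should give (E)-N,N'-[but-2-ene-1,4-diylbis(azanediylpropane-3,1-diyl)]bis{3-[3,4-bis(benzyloxy)phenyl]propanamide} F4. Hydrogenation of F4 (H2, Pd/C (10 wt% Pd), MeOH, rt; filtration under argon) should saturate the alkene and remove the four benzyl ethers under neutral conditions, returning to the route at 13.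

**Further compounds**
F1 | step 5 | di-tert-butyl (E)-but-2-ene-1,4-diylbis{[3-(1,3-dioxoisoindolin-2-yl)propyl]carbamate} | O=C1c2ccccc2C(=O)N1CCCN(C(=O)OC(C)(C)C)C/C=C/CN(C(=O)OC(C)(C)C)CCCN1C(=O)c2ccccc2C1=O
F2 | step 5 | di-tert-butyl (E)-but-2-ene-1,4-diylbis[(3-aminopropyl)carbamate] | NCCCN(C(=O)OC(C)(C)C)C/C=C/CN(C(=O)OC(C)(C)C)CCCN
F3 | step 1 | tert-butyl allyl(3-azidopropyl)carbamate | C=CCN(CCCN=[N+]=[N-])C(=O)OC(C)(C)C
F4 | step 7 | (E)-N,N'-[but-2-ene-1,4-diylbis(azanediylpropane-3,1-diyl)]bis{3-[3,4-bis(benzyloxy)phenyl]propanamide} | O=C(CCc1ccc(OCc2ccccc2)c(OCc2ccccc2)c1)NCCCNC/C=C/CNCCCNC(=O)CCc1ccc(OCc2ccccc2)c(OCc2ccccc2)c1
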